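**Retrosynthetic overview**
- Feature: the hydroxyl oxygen O9 on C9 and the ring C (dihydrofuran) oxygen on C7 stand 1,3 to each other across C8. A silicon atom parked on O9 can therefore reach C7 through a five-membered ring and bring hydrogen to C8 on the same face of a C7=C8 alkene (ring A = trimethoxyphenyl on C7, ring B = C1'–C6').
- Late disconnections: C1'–C7' (Heck reaction on a C1' bromide, then ester reduction); O4'–C7 of ring C (benzylic closure of a 1,3-diol onto the ring B phenol); C7–OH from C7–Si (oxidative removal of the tether).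
- Key disconnection: 1,2-oxasilolane back to the (E)-2,3-diarylallyl dimethylsilyl ether by asymmetric intramolecular hydrosilylation, which sets C7 and C8.
- The alkene comes from a C8–C3' Negishi union of a (Z)-2-iodo-3-arylacrylate (ring A) with an arylzinc (ring B), so its geometry is fixed before the coupling.
- Ring order: rings A and B are bought; the temporary oxasilolane forms in step 7 and is dismantled in step 8; ring C closes in step 9.

Key step: step 7

Assumption: the BINAP enantiomer is taken to be the one that steers rhodium to the alkene face that is Re at both C7 and C8.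

**Step 1**
Reactants: 1 3,4,5-trimethoxybenzaldehyde; 2 methyl (triphenylphosphoranylidene)acetate
Product: 4 methyl (Z)-2-iodo-3-(3,4,5-trimethoxyphenyl)prop-2-enoate, via iodo ylide 3 (not isolated)
Conditions: 2, NIS, CH2Cl2, −20 °C; then 1, −20 → 40 °C
Reagents that add atoms: N-iodosuccinimide, O=C1CCC(=O)N1I
Why: Electrophilic iodination of the stabilised ylide followed by a Wittig reaction places the ester trans to ring A, as stabilised ylides do with aromatic aldehydes, so iodine ends cis to ring A (Z) and any minor isomer is removed by chromatography.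

**Step 2**
Reactants: 5 4-bromo-2-methoxyphenol
Product: 6 4-bromo-2-iodo-6-methoxyphenol
Conditions: NIS, TsOH·H2O (cat.), MeCN, 0 °C → rt, dark
Reagents that add atoms: N-iodosuccinimide, O=C1CCC(=O)N1I
Why: Electrophilic aromatic iodination is steered by the free hydroxyl, whose para position is blocked by bromine, to its one open ortho carbon (the future C3').

**Step 3**
Reactants: 6 4-bromo-2-iodo-6-methoxyphenol
Product: 7 5-bromo-1-iodo-3-methoxy-2-(methoxymethoxy)benzene
Conditions: MOMCl, iPr2NEt, CH2Cl2, 0 °C → rt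
Reagents that add atoms: chloromethyl methyl ether, COCCl
Why: Williamson-type O-alkylation of the phenol gives an acetal that should withstand the organometallic, hydride, rhodium and peroxide steps and that falls off in the acid of step 9.

**Step 4**
Reactants: 7 5-bromo-1-iodo-3-methoxy-2-(methoxymethoxy)benzene; 4 methyl (Z)-2-iodo-3-(3,4,5-trimethoxyphenyl)prop-2-enoate
Product: 10 methyl (E)-2-[5-bromo-3-methoxy-2-(methoxymethoxy)phenyl]-3-(3,4,5-trimethoxyphenyl)prop-2-enoate, via arylmagnesium chloride 8 (not isolated), via arylzinc chloride 9 (not isolated)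
Conditions: 7, iPrMgCl·LiCl, THF, −30 °C; ZnCl2, −30 → 0 °C; then 4, Pd(dba)2 (3 mol %), P(2-furyl)3 (6 mol %), 25 °C
Reagents that add atoms: none
Why: Iodine–magnesium exchange touches only the carbon–iodine bond next to the chelating MOM oxygen, transmetalation to zinc spares the ester, and the Negishi coupling with the alkenyl iodide runs at 25 °C with retention of geometry (rings A and B cis), while the electron-rich aryl bromide should stay inert to zerovalent palladium carrying a weak donor phosphine.

**Step 5**
Reactants: 10 methyl (E)-2-[5-bromo-3-methoxy-2-(methoxymethoxy)phenyl]-3-(3,4,5-trimethoxyphenyl)prop-2-enoate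
Product: 11 (E)-2-[5-bromo-3-methoxy-2-(methoxymethoxy)phenyl]-3-(3,4,5-trimethoxyphenyl)prop-2-en-1-ol
Conditions: iBu2AlH (2.5 equiv), CH2Cl2, −78 → −40 °C; aq. potassium sodium tartrate
Reagents that add atoms: none
Why: 1,2-Reduction of the conjugated ester by the electrophilic aluminium hydride at low temperature leaves the alkene geometry, the aryl bromide and the MOM acetal untouched.

**Step 6**
Reactants: 11 (E)-2-[5-bromo-3-methoxy-2-(methoxymethoxy)phenyl]-3-(3,4,5-trimethoxyphenyl)prop-2-en-1-ol
Product: 12 (E)-2-[5-bromo-3-methoxy-2-(methoxymethoxy)phenyl]-3-(3,4,5-trimethoxyphenyl)allyl dimethylsilyl ether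
Conditions: (HMe2Si)2NH, hexane, 40 °C; volatiles removed in vacuo, used crude
Reagents that add atoms: 1,1,3,3-tetramethyldisilazane, C[SiH](C)N[SiH](C)C
Why: O-Silylation by nitrogen-to-oxygen silyl transfer from the disilazane is driven by loss of ammonia and leaves no salt that could poison the rhodium catalyst.

**Step 7**
Reactants: 12 (E)-2-[5-bromo-3-methoxy-2-(methoxymethoxy)phenyl]-3-(3,4,5-trimethoxyphenyl)allyl dimethylsilyl ether
Product: 13 (3S,4S)-4-[5-bromo-3-methoxy-2-(methoxymethoxy)phenyl]-2,2-dimethyl-3-(3,4,5-trimethoxyphenyl)-1,2-oxasilolane (aryl groups trans on the ring)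
Conditions: [Rh(BINAP)(acetone)2]ClO4 (5 mol %, BINAP enantiomer as required for (3S,4S)-13; from [Rh(BINAP)(nbd)]ClO4, H2, then Ar purge), acetone, 0.1 M, 25 °C
Reagents that add atoms: none
Why: Proposed new method: the Si–H bond adds oxidatively to the cationic monovalent rhodium, the tethered C7=C8 alkene binds, and suprafacial migratory insertion followed by reductive elimination places silicon on C7 and hydrogen on C8 of one and the same face. The closest known reaction type is the rhodium–bisphosphine asymmetric intramolecular hydrosilylation of (E)-3-arylallyl silyl ethers, which are disubstituted alkenes; 12 keeps their geometry (ring A trans to CH2O) and adds ring B on C8, so the trisubstituted 2,3-diaryl alkene is the untested extension. The oxasilolane closes in the 5-endo-trig mode, the 4-exo alternative (silicon to C8) being disfavoured by ring strain and by the fully substituted C8. C8 is set by the alkene face that the C2-symmetric ligand leaves open, and C7 follows from it through syn addition, which on the (E)-alkene turns the cis aryl groups of 12 into trans aryl groups on the ring. The step needs facial selectivity (ligand), regioselectivity (the short O9–C9 tether) and chemoselectivity over C–Br and the MOM acetal (neutral medium, 25 °C, electron-rich aryl bromide), and moderate dilution keeps the addition intramolecular.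

**Step 8**
Reactants: 13 (3S,4S)-4-[5-bromo-3-methoxy-2-(methoxymethoxy)phenyl]-2,2-dimethyl-3-(3,4,5-trimethoxyphenyl)-1,2-oxasilolane
Product: 14 (1S,2S)-2-[5-bromo-3-methoxy-2-(methoxymethoxy)phenyl]-1-(3,4,5-trimethoxyphenyl)propane-1,3-diol
Conditions: 30% aq. H2O2, KF, KHCO3, THF–MeOH (1:1), 25 °C
Reagents that add atoms: hydrogen peroxide, OO
Why: In the Tamao–Kumada oxidation the peroxide adds to the fluoride-activated alkoxysilane and C7 migrates from silicon to oxygen with retention, so C7–Si becomes the (7S)-carbinol, O9 is released and C8 is not touched.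

**Step 9**
Reactants: 14 (1S,2S)-2-[5-bromo-3-methoxy-2-(methoxymethoxy)phenyl]-1-(3,4,5-trimethoxyphenyl)propane-1,3-diol
Product: 16 [(2R,3S)-5-bromo-7-methoxy-2-(3,4,5-trimethoxyphenyl)-2,3-dihydro-1-benzofuran-3-yl]methanol, via free phenol 15 (not isolated)
Conditions: conc. HCl (to 0.3 M), MeOH–THF (2:1), 40 °C
Reagents that add atoms: none
Why: Acid-catalysed acetal exchange removes the MOM group and SN1 etherification follows, in which the C7 cation stabilised by the para-methoxy group of ring A is captured by O4' on the face anti to the CH2OH on C8; this gives the trans (7R,8S) ring C, a cis product can re-ionise and drain to trans, and any SN2-like component on the (7S)-alcohol leads to the same isomer.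

**Step 10**
Reactants: 16 [(2R,3S)-5-bromo-7-methoxy-2-(3,4,5-trimethoxyphenyl)-2,3-dihydro-1-benzofuran-3-yl]methanol; 17 methyl acrylate
Product: 18 methyl (E)-3-[(2R,3S)-3-(hydroxymethyl)-7-methoxy-2-(3,4,5-trimethoxyphenyl)-2,3-dihydro-1-benzofuran-5-yl]prop-2-enoate
Conditions: Pd(OAc)2 (5 mol %), P(o-tol)3 (12 mol %), Et3N, DMF, 100 °C
Reagents that add atoms: none
Why: In the Mizoroki–Heck reaction, oxidative addition of C1'–Br to zerovalent palladium, syn insertion of the acrylate and syn β-hydride elimination give the (E)-cinnamate, and the free alcohol and the two non-enolisable stereocentres are not affected.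

**Step 11**
Reactants: 18 methyl (E)-3-[(2R,3S)-3-(hydroxymethyl)-7-methoxy-2-(3,4,5-trimethoxyphenyl)-2,3-dihydro-1-benzofuran-5-yl]prop-2-enoate
Product: 19 (7R,8S,7'E)-3,4,5,5'-tetramethoxy-4',7-epoxy-8,3'-neolign-7'-ene-9,9'-diol
Conditions: iBu2AlH (4 equiv), CH2Cl2, −78 → −20 °C; aq. potassium sodium tartrate
Reagents that add atoms: none
Why: After one equivalent is consumed by the free hydroxyl, 1,2-reduction of the cinnamate ester by the aluminium hydride gives the (E)-allylic alcohol without touching the alkene, ring C or the stereocentres.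

**Compound list**
1 | 3,4,5-trimethoxybenzaldehyde | COc1cc(C=O)cc(OC)c1OC | starting material
2 | methyl (triphenylphosphoranylidene)acetate | COC(=O)C=P(c1ccccc1)(c1ccccc1)c1ccccc1 | starting material
3 | methyl iodo(triphenylphosphoranylidene)acetate | COC(=O)C(I)=P(c1ccccc1)(c1ccccc1)c1ccccc1 | intermediate
4 | methyl (Z)-2-iodo-3-(3,4,5-trimethoxyphenyl)prop-2-enoate | COc1cc(/C=C(\I)C(=O)OC)cc(OC)c1OC | intermediate
5 | 4-bromo-2-methoxyphenol | COc1cc(Br)ccc1O | starting material
6 | 4-bromo-2-iodo-6-methoxyphenol | COc1cc(Br)cc(I)c1O | intermediate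
7 | 5-bromo-1-iodo-3-methoxy-2-(methoxymethoxy)benzene | COCOc1c(I)cc(Br)cc1OC | intermediate
8 | [5-bromo-3-methoxy-2-(methoxymethoxy)phenyl]magnesium chloride | COCOc1c([Mg]Cl)cc(Br)cc1OC | intermediate
9 | [5-bromo-3-methoxy-2-(methoxymethoxy)phenyl]zinc chloride | COCOc1c([Zn]Cl)cc(Br)cc1OC | intermediate
10 | methyl (E)-2-[5-bromo-3-methoxy-2-(methoxymethoxy)phenyl]-3-(3,4,5-trimethoxyphenyl)prop-2-enoate | COc1cc(/C=C(/C(=O)OC)c2cc(Br)cc(OC)c2OCOC)cc(OC)c1OC | intermediate
11 | (E)-2-[5-bromo-3-methoxy-2-(methoxymethoxy)phenyl]-3-(3,4,5-trimethoxyphenyl)prop-2-en-1-ol | COc1cc(/C=C(/CO)c2cc(Br)cc(OC)c2OCOC)cc(OC)c1OC | intermediate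
12 | (E)-2-[5-bromo-3-methoxy-2-(methoxymethoxy)phenyl]-3-(3,4,5-trimethoxyphenyl)allyl dimethylsilyl ether | COc1cc(/C=C(/CO[SiH](C)C)c2cc(Br)cc(OC)c2OCOC)cc(OC)c1OC | intermediate
13 | (3S,4S)-4-[5-bromo-3-methoxy-2-(methoxymethoxy)phenyl]-2,2-dimethyl-3-(3,4,5-trimethoxyphenyl)-1,2-oxasilolane (aryl groups trans) | COc1cc([C@@H]2[C@H](CO[Si]2(C)C)c3cc(Br)cc(OC)c3OCOC)cc(OC)c1OC | intermediate
14 | (1S,2S)-2-[5-bromo-3-methoxy-2-(methoxymethoxy)phenyl]-1-(3,4,5-trimethoxyphenyl)propane-1,3-diol | COc1cc([C@@H](O)[C@H](CO)c2cc(Br)cc(OC)c2OCOC)cc(OC)c1OC | intermediate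
15 | (1S,2S)-2-(5-bromo-2-hydroxy-3-methoxyphenyl)-1-(3,4,5-trimethoxyphenyl)propane-1,3-diol | COc1cc([C@@H](O)[C@H](CO)c2cc(Br)cc(OC)c2O)cc(OC)c1OC | intermediate
16 | [(2R,3S)-5-bromo-7-methoxy-2-(3,4,5-trimethoxyphenyl)-2,3-dihydro-1-benzofuran-3-yl]methanol | COc1cc([C@@H]2Oc3c(OC)cc(Br)cc3[C@H]2CO)cc(OC)c1OC | intermediate
17 | methyl acrylate | C=CC(=O)OC | starting material
18 | methyl (E)-3-[(2R,3S)-3-(hydroxymethyl)-7-methoxy-2-(3,4,5-trimethoxyphenyl)-2,3-dihydro-1-benzofuran-5-yl]prop-2-enoate | COc1cc([C@@H]2Oc3c(OC)cc(/C=C/C(=O)OC)cc3[C@H]2CO)cc(OC)c1OC | intermediate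
19 | (7R,8S,7'E)-3,4,5,5'-tetramethoxy-4',7-epoxy-8,3'-neolign-7'-ene-9,9'-diol | COc1cc([C@@H]2Oc3c(OC)cc(/C=C/CO)cc3[C@H]2CO)cc(OC)c1OC | target

**Totals**
Total step count: 11. Longest linear sequence: 10 steps (5 to 19, steps 2–11).

**The three steps most likely to fail**

*First, step 7.*
- What may go wrong: the crowded trisubstituted alkene may bind too weakly to the rhodium silyl hydride. Turnover could then stall, the Si–H bond could be spent on reduction of the acetone solvent, the double bond could migrate towards C9, or the ligand could tell the two faces apart poorly.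
- Fallback: it uses known chemistry, sets out from 11 and returns at 14.
- Alcohol 11 is capped (tBuPh2SiCl, imidazole, DMF) as the tert-butyldiphenylsilyl ether F1.
- Asymmetric hydroboration follows with monoisopinocampheylborane made from (−)-α-pinene (THF, −25 °C), a reagent established for trisubstituted and aryl-substituted alkenes. It puts boron on the less substituted C7 and hydrogen on C8 in a syn manner and gives the dialkylborane F2.
- Oxidation of F2 in the same flask (NaOH, H2O2, retention) leads to the mono-protected (1S,2S)-diol F3.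
- Bu4NF in THF then frees 14.
- The antipode of the borane is chosen by analogy with 1-substituted cycloalkenes, and the other antipode is equally accessible. Enantiomeric purity can be raised by crystallisation at the stage of 14 or 16.

*Second, step 9.*
- What may go wrong: the C7 cation may fragment with loss of the C9 carbon, lose the proton on C8 and so erase that stereocentre, or stay trapped by the solvent instead of closing.
- Fallback: it sets out from 14 and returns at 16, and it uses the C7 configuration set in step 7.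
- The primary hydroxyl is silylated selectively (tBuMe2SiCl, imidazole, CH2Cl2, 0 °C) to the O9 tert-butyldimethylsilyl ether F4.
- The aryl MOM group is removed under near-neutral conditions (Me3SiOTf, 2,2'-bipyridyl, CH2Cl2, 0 °C, then water) to give the phenol F5.
- Intramolecular Mitsunobu etherification (PPh3, DIAD, THF, 0 °C) closes O4'–C7 with inversion, (7S) to (7R), to the silyl-protected trans dihydrobenzofuran F6.
- Bu4NF in THF gives 16.

*Third, step 4.*
- What may go wrong: crowding around the carbon–iodine bond (ester on one side, ring A cis on the other) may slow the coupling. Geometric isomerisation at the alkenylpalladium stage, homocoupling of the arylzinc or insertion into the carbon–bromine bond could then take over.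
- Fallback: it sets out from 8 (generated from 7 as in step 4) and from 1, and it returns at 10. It builds the C7=C8 bond by condensation instead of the C8–C3' bond by coupling.
- Grignard reagent 8 opens oxirane (CuI cat., THF, −30 → 0 °C) to the 2-arylethanol F7.
- TEMPO and PhI(OAc)2 in MeCN–water oxidise F7 to the arylacetic acid F8.
- Perkin condensation with 1 (Ac2O, Et3N, 100 °C) gives the (E)-2,3-diarylacrylic acid F9 with the aryl groups cis, the normal outcome of this condensation.
- MeI and K2CO3 in DMF give ester 10.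

**Further compounds**
F1 | step 7 | (E)-2-[5-bromo-3-methoxy-2-(methoxymethoxy)phenyl]-3-(3,4,5-trimethoxyphenyl)allyl tert-butyldiphenylsilyl ether | COc1cc(/C=C(/CO[Si](c2ccccc2)(c2ccccc2)C(C)(C)C)c2cc(Br)cc(OC)c2OCOC)cc(OC)c1OC
F2 | step 7 | [(1S,2S)-2-[5-bromo-3-methoxy-2-(methoxymethoxy)phenyl]-3-(tert-butyldiphenylsilyloxy)-1-(3,4,5-trimethoxyphenyl)propyl](isopinocampheyl)borane | C[C@@H]1[C@H](C[C@H]2C[C@@H]1C2(C)C)B[C@H](c1cc(OC)c(OC)c(OC)c1)[C@H](CO[Si](c1ccccc1)(c1ccccc1)C(C)(C)C)c1cc(Br)cc(OC)c1OCOC
F3 | step 7 | (1S,2S)-2-[5-bromo-3-methoxy-2-(methoxymethoxy)phenyl]-3-(tert-butyldiphenylsilyloxy)-1-(3,4,5-trimethoxyphenyl)propan-1-ol | COc1cc([C@@H](O)[C@H](CO[Si](c2ccccc2)(c2ccccc2)C(C)(C)C)c2cc(Br)cc(OC)c2OCOC)cc(OC)c1OC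
F4 | step 9 | (1S,2S)-2-[5-bromo-3-methoxy-2-(methoxymethoxy)phenyl]-3-(tert-butyldimethylsilyloxy)-1-(3,4,5-trimethoxyphenyl)propan-1-ol | COc1cc([C@@H](O)[C@H](CO[Si](C)(C)C(C)(C)C)c2cc(Br)cc(OC)c2OCOC)cc(OC)c1OC
F5 | step 9 | 4-bromo-2-[(1S,2S)-3-(tert-butyldimethylsilyloxy)-1-hydroxy-1-(3,4,5-trimethoxyphenyl)propan-2-yl]-6-methoxyphenol | COc1cc([C@@H](O)[C@H](CO[Si](C)(C)C(C)(C)C)c2cc(Br)cc(OC)c2O)cc(OC)c1OC
F6 | step 9 | (2R,3S)-5-bromo-3-[(tert-butyldimethylsilyloxy)methyl]-7-methoxy-2-(3,4,5-trimethoxyphenyl)-2,3-dihydro-1-benzofuran | COc1cc([C@@H]2Oc3c(OC)cc(Br)cc3[C@H]2CO[Si](C)(C)C(C)(C)C)cc(OC)c1OC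
F7 | step 4 | 2-[5-bromo-3-methoxy-2-(methoxymethoxy)phenyl]ethanol | COCOc1c(CCO)cc(Br)cc1OC
F8 | step 4 | [5-bromo-3-methoxy-2-(methoxymethoxy)phenyl]acetic acid | COCOc1c(CC(=O)O)cc(Br)cc1OC
F9 | step 4 | (E)-2-[5-bromo-3-methoxy-2-(methoxymethoxy)phenyl]-3-(3,4,5-trimethoxyphenyl)prop-2-enoic acid | COc1cc(/C=C(/C(=O)O)c2cc(Br)cc(OC)c2OCOC)cc(OC)c1OC
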